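A chemist who must say what leads after 40 min in cedar and in maple has the noon and dusk runs to go on:

| setting | noon | dusk | cedar | maple |
|---|---|---|---|---|
| L | 0.025 M | 0.038 M | 0.050 M | 0.050 M |
| temperature | 95 °C | 108 °C | 115 °C | 100 °C |
| remark | run made earlier | run made earlier |  |  |
| time |  |  | 40 min | 40 min |

| run | time / min | G / % | L / % | Q / % | D / % |
|---|---|---|---|---|---|
| noon | 4.00 | 3.1 | 74.8 | 9.9 | 0.7 |
| noon | 10.0 | 8.7 | 51.4 | 19.3 | 1.8 |
| noon | 20.0 | 16.1 | 27.8 | 26.2 | 6.3 |
| noon | 30.0 | 22.0 | 16.6 | 28.1 | 10.6 |
| noon | 40.0 | 26.2 | 9.7 | 27.2 | 15.9 |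
| dusk | 4.00 | 12.6 | 37.6 | 23.5 | 3.3 |
| dusk | 10.0 | 25.6 | 11.3 | 28.3 | 12.4 |
| dusk | 20.0 | 32.2 | 1.5 | 20.8 | 25.9 |
| dusk | 30.0 | 34.2 | 0.1 | 12.2 | 34.4 |
| dusk | 40.0 | 34.1 | 0.5 | 7.0 | 40.5 |

(readings scatter by 0.3 percentage points)

1. which of these there is most of at the end, counted by the L in it, cedar (L / D / G / Q)
2. which of these there is most of at the end, counted by the L in it, maple (L / D / G / Q)
3. amount of the one of these that there is most of at the end, in percent of the L charged, cedar
4. amount of the one of these that there is most of at the end, in percent of the L charged, maple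

- a reading of L is of its free form alone

In the dusk run, D reads 34.4 % against 34.2 % of G at 30.0 min, a tie within the scatter of 0.3 percentage points, so we take that as the crossing time, 30.0 min, the time at which D, growing as Q falls, draws level with G. The bench rule of thumb says that, at a fixed charge, 10.0 K more doubles a rate and so halves the times of a run. Applied to dusk, it puts the crossing at 18.5 min in cedar, inside the 40 min, and at 52.2 min in maple, beyond it, so of these two we expect D ahead in cedar and G ahead in maple.

The border of the rule for maple is the ratio of the asked time to the crossing time, 1.33: on this reckoning G stays ahead in maple so long as the 8.00 K between maple and dusk stretch the times by more than that, and the rule's stretch is 1.74. The fall of L reads 3.26 times faster in dusk than in noon, where the rule gives 2.46, but dusk differs from noon in its charge as well as in its temperature, so this reading does not tell the two apart. The rule also says nothing of the charge, and both new flasks hold 0.050 M against the 0.038 M of dusk. For the amounts, we would put D in cedar a little under the 47.5 % of Q and D together at dusk's last reading, and G in maple under dusk's 34.1 %.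

The forecast, made from the same runs, says D at 44 % (39 % to 48 %) for cedar, on the ground that “L is gone and Q is nearly all converted”, and G at 30.5 % (27 % to 35 %) for maple.

The flasks give D at 45.1 % in cedar, with G at 34.6 %, and G at 28.3 % in maple, with D at 23.0 %.

    L ⇌ E (K = 13.0, k = 0.0226 min⁻¹, Ea = 120 kJ mol⁻¹, ΔH = −55.0 kJ mol⁻¹)
    E → G (k = 0.132 min⁻¹, Ea = 98.0 kJ mol⁻¹)
    L → Q (k = 0.0489 min⁻¹, Ea = 116 kJ mol⁻¹)
    L → G (k = 0.0120 min⁻¹, Ea = 126 kJ mol⁻¹)
    Q → D (k = 0.0271 min⁻¹, Ea = 104 kJ mol⁻¹)
    2 L → Z (k = 0.697 M⁻¹ min⁻¹, Ea = 78.0 kJ mol⁻¹)
    (constants at 100 °C)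

In cedar the reckoned crossing time of 18.5 min falls before 20.0 min, and at that later time D stands at 37.8 % against 34.5 % of G. G holds the lead in maple because of the path from E to G: with that path struck out, G at the end of maple falls from 28.3 % to 10.3 %, and the answer turns. In the neighbour flask, cedar repeated at 90 °C, the same rule stretches the crossing time to 104 min, beyond 40 min, and that flask ends with D at 7.10 % under G at 16.2 %.

The runs stem from a simulated flask on assumed constants; scatter was added.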